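(Readings and results stem from a simulated flask with constants of no real substance; scatter was added.)

Start late, with the readings at 40.0 min: the birch run keeps 49% of its starting material, and the cedar run keeps 56%.

| setting | birch | cedar | flask |
|---|---|---|---|
| starting material | 0.014 M | 0.022 M | 0.010 M |
| gas | 3.1 mM (held) | 3.1 mM (held) | 3.1 mM (held) |
| remark | run made earlier | run made earlier |  |
| time |  |  | 1.0 h |

- birch (time / min: target / %, starting material / %): 6.00: 6, 94; 12.0: 12, 85; 20.0: 18, 76; 25.0: 23, 68; 30.0: 29, 62; 40.0: 34, 49
- cedar (time / min: target / %, starting material / %): 2.50: 4, 93; 8.00: 7, 92; 12.0: 11, 87; 20.0: 14, 79; 30.0: 23, 65; 40.0: 23, 56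

(each reading ± 1.5 percentage points)

- the numbers in the tables scatter with a standard deviation of 1.5 percentage points
- at the start none of the gas is in solution

- target at 1.0 h, in percent of the starting material charged
- the change that raises the amount of target at 1.0 h, in percent of the starting material charged most ("none" if none brings more than 2 percentage points) (red / grey / none)
- amount of target at 1.0 h, in percent of the starting material charged, after grey

- red: doubling the saturation concentration of gas, all else as stated
- grey: doubling the transfer coefficient of the gas, all else as stated

Turn those shares into concentrations. Birch has used 0.179 mM min⁻¹ on average and cedar 0.242 mM min⁻¹, more. The rate therefore rises with c(starting material), so gas transfer is not the rate-limiting step, and I take c(gas) as held near saturation.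

Which order fits? If the rate goes as the square root of c(starting material), the root of the remaining share falls on a straight line. Birch then reaches zero at 133 min and cedar at 159 min. Their ratio, 1.20, stands near the root of the charge ratio, 1.25, and below the charge ratio itself, 1.57. So you scale by that root and average: 110 min is the emptying time, the moment this flask's root line reaches zero.

At 1.0 h the flask then keeps 20.6%. Part of the reacted material is missing from the target reading at 40.0 min: 33.3% in birch and 47.7% in cedar, a share that reads higher in the run with the larger charge. Scaled to this flask it is 23.8%, so my reckoning gives 60.5% target. Grey should change little, and red should be best.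

The forecast says 34%, red and 36% after grey, on “about 66% converts by 1 h”. My reckoning converts more, 79.4%.

The flask gives 55.9% target; red adds 16 percentage points, grey 0.12 points, leaving 56.0% after grey.

    starting material + reagent → target, rate k1*[starting material]^0.5*[reagent]^0.5 (k = 0.0260 min⁻¹)
    gas ⇌ reagent, rate k2*(csat - [reagent]) (kL = 4.67 min⁻¹)
    starting material + target → side product (k = 1.02 M⁻¹ min⁻¹)

Reagent in the flask stands at 99.2% of saturation at 0.500 h. The emptying time of 110 min put 20.6% of the starting material in the flask at 1.0 h, and 25% is there. A neighbouring flask, read at 2.5 h, lies past that time, and it holds 0% starting material and 74.6% target.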